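common to all: free catalyst 0.1 mol%; racemization catalyst 5 mol%

| charge | left-handed substrate | right-handed substrate | partner | remark | time |
|---|---|---|---|---|---|
| Saturday's | 0.10 M | 0.10 M | 2.5 equiv (in portions, 4) | the very flask that is asked about, followed so far; portions every 20 h |  |
| Tuesday's | 0.067 M | 0.067 M | 2.5 equiv (in portions, 4) | run made earlier; portions every 20 h |  |
| flask | 0.10 M | 0.10 M | 2.50 equiv (in portions, 4) | the portions of partner follow each other after 20 h, the first at the start | 3.0 d |

A small charge of racemate is what this flask has to turn: 0.10 M of each substrate, c(left-handed substrate) equal to c(right-handed substrate). Partner at 2.50 equiv on the left-handed substrate comes to 125% of the two substrates together, more than they need at one partner per product, so over the whole charge the substrates are the limiting reagent. But partner comes in 4 portions, each 31.2% of the substrates, so the balance at a given moment is drawn up over the partner delivered until then.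

| run | time / h | left-handed product / % |
|---|---|---|
| Saturday's | 6.00 | 3 |
| Saturday's | 12.0 | 7 |
| Saturday's | 20.0 | 11 |
| Saturday's | 25.0 | 14 |
| Saturday's | 30.0 | 19 |
| Saturday's | 40.0 | 24 |
| Tuesday's | 3.00 | 1 |
| Tuesday's | 10.0 | 5 |
| Tuesday's | 20.0 | 7 |
| Tuesday's | 30.0 | 13 |
| Tuesday's | 40.0 | 16 |
| Tuesday's | 48.0 | 17 |

(standard deviation of a reading: 1.5 percentage points)

- free catalyst is single-handed; left-handed substrate and right-handed substrate are mirror images of each other, charged as a racemate, each of them at the stated concentration
- what was read earlier has a scatter of 1.5 percentage points, one standard deviation

Saturday's flask is the flask asked about, and at 40.0 h, with 2.00 portions delivered and the next about to fall, it reads 24%. That reading, over the partner delivered, gives 38.4%. This is the portion yield: left-handed product just before a portion, divided by partner delivered until then, both in percent of the substrates. It is a reading, with a scatter of 1.5 percentage points in its numerator.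

- amount of left-handed product in percent of the left-handed substrate and right-handed substrate together charged, at 8.0 h, 20 h, 40 h and 3.0 d

My own reckoning holds the portion yield steady, so each interval of 20 h adds 12.0% of the substrates; it keeps that pace after the last portion too, and so 3.0 d gives 43.2%. The forecast gives 4.7%, 12%, 24% and 38%, lower than mine at the end, and says: “This last value is an extrapolation, so its range is wide”.

The flask gives 6.02%, 11.4%, 24.3% and 43.3%.

    partner + free catalyst + left-handed substrate → free catalyst + left-handed product (k = 0.850 M⁻² s⁻¹)
    partner + free catalyst + right-handed substrate → free catalyst + right-handed product (k = 0.290 M⁻² s⁻¹)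
    left-handed substrate + racemization catalyst ⇌ right-handed substrate + racemization catalyst, rate k3*[racemization catalyst]*[left-handed substrate] forward; the back reaction follows from the equilibrium constant (k = 0.00180 M⁻¹ s⁻¹)
    free catalyst ⇌ dormant form (K = 0.800, k = 2.20 × 10⁻⁶ s⁻¹)

At 2.50 d, just before the last addition, the flask holds 36.3% left-handed product beside 14.1% right-handed product, and 34.6% of the partner charge is still there. Over the 3.00 portions delivered, the portion yield is 38.8%. On Tuesday's run, with 0.067 M of each substrate and the same portion share, the reading of 16% at 40.0 h gives a portion yield of 25.6%.

The data come from a simulation on assumed constants; scatter was added.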